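- You start from the blue run: by 25.0 h its electrophile reads 78.4 % and its target 0.9 %. The electrophile lost is more than the target shows, so you read the loss as two electrophile going to homo dimer, a second-order step.

| setting | blue | flask |
|---|---|---|
| electrophile | 0.050 M | 0.10 M |
| solid nucleophile | 0.20 M | 0.200 M |
| remark | run made earlier |  |
| time |  | 10 d |

blue run (percent of the electrophile charged)

| time / h | electrophile / % | target / % |
|---|---|---|
| 2.00 | 98.5 | 0.3 |
| 6.00 | 94.6 | 0.7 |
| 12.0 | 88.5 | 0.1 |
| 15.0 | 85.9 | 0 |
| 25.0 | 78.4 | 0.9 |

(scatter of a reading: 0.5 percentage points)

- percent here means electrophile units held: one homo dimer or idle adduct counts as two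
- what is said of target includes idle adduct
- solid nucleophile is a solid; its amount is given per volume of the solution
- the numbers in the tables scatter with a standard deviation of 0.5 percentage points
- steps thought possible: nucleophile + acid set free <-> protonated nucleophile; 2 electrophile -> homo dimer; electrophile + target <-> idle adduct; solid nucleophile <-> nucleophile; electrophile + nucleophile -> acid set free + target
- at the start none of the solid nucleophile is in solution
- in an amount of target, one idle adduct counts as one target
- the earlier runs do not show how much of nucleophile is bound; that part of a forecast is a guess

- part of the electrophile that has reacted at 10 d
- share of free nucleophile in free nucleophile and protonated nucleophile together, at 10 d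

- Let [electrophile] fall at k times [electrophile] squared; solving that step on the last blue reading gives k = 0.220 M⁻¹ h⁻¹, a reading that carries the scatter. Now define the dose D as k times [electrophile] at the start times the time, which for the new flask at the asked time is 5.29.
- Solve both ends of this one step. At small D the share lost is about D, and at large D the share left is about one over D. One over one plus D joins them.
- First rung of the ladder: the new flask reaches a dose of one at 1.89 d, earlier than 10 d, so the asked time lies at the large-D end.
- Second rung: at 10 d the dose reckons a share left of 15.9 %, so your own reckoning commits to 84.1 % of the electrophile reacted.
- Slowest rung: at the blue pace of target, a whole charge takes 116 d, longer than the asked time, so you keep target out of the dose. That pace rests on a reading close to the scatter.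
- For the reacted part the forecast gives 85 %, which is 0.9 percentage points above your reckoning; for the free share it gives 45 %, and of that it says: “its solubility and the binding are unknown, so fr is a guess”.
- The flask gives a reacted part of 87.2 % and a free share of 69.7 %, so the free share stands 25 points above the forecast. At 10.0 d target stands at 9.58 %. The share left reckoned from the dose, 15.9 %, stands above the 13 % of electrophile left in the flask, a gap of 2.9 points.

    nucleophile + acid set free ⇌ protonated nucleophile, settled at all times (K = 2100 M⁻¹)
    2 electrophile → homo dimer (k = 0.103 M⁻¹ h⁻¹)
    electrophile + target ⇌ idle adduct, settled at all times (K = 6.10 M⁻¹)
    solid nucleophile ⇌ nucleophile, rate k4*(cs4 - [nucleophile]) while solid is left; crystals form when [nucleophile] > cs4 (solubility = 35.0 mM, k = 0.00795 h⁻¹)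
    electrophile + nucleophile → acid set free + target (k = 0.115 M⁻¹ h⁻¹)

- Take the neighbour flask with 0.060 M of electrophile: its dose at 10 d is 3.17, which reckons a share left of 24.0 %. Computed, that flask keeps 19 %, and its reacted part is 81.4 %.

The readings are simulated from invented constants; the scatter is artificial.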